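**Retrosynthetic overview**

- Feature: in ring A the geranyl carbon C6 lies between the oxygenated carbons C5 and C7 and para to C8a–O1. This is a 2-alkylresorcinol with a para ether oxygen, the pattern a cyclobutenone/siloxyalkyne benzannulation produces.
- Disconnections: C4–C4a (Friedel–Crafts acylation, ring C), then ring A by benzannulation (C5–C6 and C7–C8) from a chiral 3-alkoxycyclobutenone and a geranyl siloxyalkyne, then C2–O1 by Mitsunobu inversion of an (R)-β-hydroxy ester.
- Ring order: ring B is bought, ring A is built in step 8, ring C is closed in step 11. C2 is set in step 3 and inverted once in step 5.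
- Protection: the ring B phenol is carried as a triisopropylsilyl (TIPS) ether, so that one buffered fluoride step ends the route and no acid deprotection meets the geranylresorcinol.

Key step: step 8

**Route**

Step 1
Reactants: 1 methyl 3-hydroxy-4,5-dimethoxybenzoate
Product: 2 methyl 3,4-dimethoxy-5-(triisopropylsilyloxy)benzoate
Conditions: TIPSCl, imidazole, DMF, rt
Reagents that add atoms: triisopropylsilyl chloride, CC(C)[Si](Cl)(C(C)C)C(C)C
Why: Standard imidazole-promoted O-silylation of a phenol; the aryl TIPS ether masks the only acidic OH through the enolate, Mitsunobu and thermal steps and is later removed by fluoride without acid.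

Step 2
Reactants: 2 methyl 3,4-dimethoxy-5-(triisopropylsilyloxy)benzoate
Product: 3 methyl 3-[3,4-dimethoxy-5-(triisopropylsilyloxy)phenyl]-3-oxopropanoate
Conditions: MeOAc (2 equiv), LiN(SiMe3)2 (3.2 equiv), THF, −78 → −20 °C; aq. NH4Cl
Reagents that add atoms: methyl acetate, CC(=O)OC
Why: Crossed Claisen condensation of a non-enolisable aryl ester with the lithium enolate of methyl acetate, driven by deprotonation of the β-keto ester by the excess base.

Step 3
Reactants: 3 methyl 3-[3,4-dimethoxy-5-(triisopropylsilyloxy)phenyl]-3-oxopropanoate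
Product: 4 methyl (R)-3-hydroxy-3-[3,4-dimethoxy-5-(triisopropylsilyloxy)phenyl]propanoate
Conditions: RuCl[(R,R)-TsDPEN](p-cymene) (1 mol%), HCO2H/Et3N (5:2), 30 °C
Reagents that add atoms: none
Why: Noyori asymmetric transfer hydrogenation of an aryl ketone, in which the (R,R)-TsDPEN ruthenium hydride attacks the carbonyl face that gives the (R)-carbinol, the same sense as for acetophenone since aryl outranks CH2CO2Me, and the ring has no ortho substituent to disturb the aryl/arene contact that controls the face.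

Step 4
Reactants: 5 3-ethoxycyclobut-2-en-1-one
Product: 6 cyclobutane-1,3-dione
Conditions: 0.5 M aq. HCl, 0 °C → rt; freeze-dry; use at once
Reagents that add atoms: water, O
Why: Acid hydrolysis of the vinylogous ester (addition of water at C3, loss of ethanol) frees the strongly acidic dione, which is used fresh because it tends to ring-open on storage.

Step 5
Reactants: 4 methyl (R)-3-hydroxy-3-[3,4-dimethoxy-5-(triisopropylsilyloxy)phenyl]propanoate; 6 cyclobutane-1,3-dione
Product: 7 methyl (S)-3-[3,4-dimethoxy-5-(triisopropylsilyloxy)phenyl]-3-[(3-oxocyclobut-1-en-1-yl)oxy]propanoate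
Conditions: PPh3, DIAD, THF, 0 °C → rt
Reagents that add atoms: none
Why: Mitsunobu etherification with an acidic cyclic 1,3-dione enol as the oxygen nucleophile, in which SN2 displacement of the alkoxyphosphonium ion inverts the carbinol carbon from (R) to (S), the low pKa of the nucleophile keeps the medium too weakly basic for β-elimination to the cinnamate, and ring B (its 4-methoxy group twisted by two neighbours) stabilises a benzylic cation too little for an SN1 leak.

Step 6
Reactants: 8 geranyl bromide
Product: 9 (E)-5,9-dimethyldeca-4,8-dien-1-yne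
Conditions: HC≡CMgBr (2 equiv), CuCl (10 mol%), THF, 0 °C → rt
Reagents that add atoms: ethynylmagnesium bromide, C#C[Mg]Br
Why: Copper-catalysed coupling of an alkynyl Grignard reagent with a primary allylic bromide, which substitutes at the α-carbon with retention of the E alkene and avoids the strongly basic media that would isomerise the skipped enyne.

Step 7
Reactants: 9 (E)-5,9-dimethyldeca-4,8-dien-1-yne
Product: 12 (E)-5,9-dimethyl-1-(triisopropylsilyloxy)deca-4,8-dien-1-yne, via lithium acetylide 10 (not isolated), via lithium ynolate 11 (not isolated)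
Conditions: LiN(SiMe3)2, THF, −78 °C; t-BuOOLi (from t-BuOOH, LiN(SiMe3)2), −78 → 0 °C; TIPSOTf, −78 → 0 °C
Reagents that add atoms: tert-butyl hydroperoxide (used as its lithium salt), CC(C)(C)OO; triisopropylsilyl triflate, CC(C)[Si](OS(=O)(=O)C(F)(F)F)(C(C)C)C(C)C
Why: Oxygenation of the lithium acetylide by electrophilic oxygen transfer from lithium tert-butyl peroxide gives the ynolate, which the bulky silyl triflate traps on oxygen; this is the established route from terminal alkynes to TIPS ynol ethers, and the terminal C–H is far more acidic than the doubly activated CH2.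

Step 8
Reactants: 7 methyl (S)-3-[3,4-dimethoxy-5-(triisopropylsilyloxy)phenyl]-3-[(3-oxocyclobut-1-en-1-yl)oxy]propanoate; 12 (E)-5,9-dimethyl-1-(triisopropylsilyloxy)deca-4,8-dien-1-yne
Product: 17 methyl (S)-3-[3,4-dimethoxy-5-(triisopropylsilyloxy)phenyl]-3-[4-geranyl-3-hydroxy-5-(triisopropylsilyloxy)phenoxy]propanoate, via vinylketene 13 (not isolated), via 4-vinylcyclobutenone 14 (not isolated), via dienylketene 15 (not isolated), via cyclohexadienone 16 (not isolated)
Conditions: 12 (1.5 equiv), toluene (0.3 M), sealed tube, argon, 80 → 110 °C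
Reagents that add atoms: none
Why: Heating opens cyclobutenone 7 by four-electron electrocyclic cleavage of its C(=O)–CH2 bond to the alkoxy vinylketene 13, whose ketene unit adds [2+2] to the electron-rich triple bond of 12 to give 4-vinylcyclobutenone 14; a second four-electron opening gives dienylketene 15, which closes by six-electron electrocyclisation to cyclohexadienone 16 and tautomerises to phenol 17. This is the Danheiser benzannulation in its siloxyalkyne form, which gives resorcinol monosilyl ethers from cyclobutenones. Ring A is closed by thermal disrotatory six-electron electrocyclisation between the ketene carbon and the terminal CH2 of the former alkoxyvinyl group, after the two alkyne carbons have been inserted as the geranyl carbon C6 and one oxygenated neighbour (new bonds C5–C6 and C7–C8 in flavanone numbering). No stereocentre is created: the sp3 ring carbon of 14 is transient, and the C2 centre, insulated by its ether oxygen, passes unchanged through neutral thermal conditions. The one selectivity needed is the orientation of the [2+2] step, and the polarisation of the ynol ether secures it: the geranyl-bearing β-carbon is the nucleophilic terminus and bonds to the electrophilic ketene carbon, so geranyl ends ortho to the new hydroxyl, the silyloxy carbon lies beyond it and the ether oxygen is para. The siloxyalkyne is far more reactive toward the ketene than the trisubstituted geranyl alkenes or the ester, and its excess keeps the vinylketene from acylating the product phenol.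

Step 9
Reactants: 17 methyl (S)-3-[3,4-dimethoxy-5-(triisopropylsilyloxy)phenyl]-3-[4-geranyl-3-hydroxy-5-(triisopropylsilyloxy)phenoxy]propanoate
Product: 18 methyl (S)-3-[3,4-dimethoxy-5-(triisopropylsilyloxy)phenyl]-3-[4-geranyl-3,5-bis(triisopropylsilyloxy)phenoxy]propanoate
Conditions: TIPSOTf, 2,6-lutidine, CH2Cl2, 0 °C → rt
Reagents that add atoms: triisopropylsilyl triflate, CC(C)[Si](OS(=O)(=O)C(F)(F)F)(C(C)C)C(C)C
Why: Triflate-mediated silylation of the hindered phenol makes the two carbons ortho to the ether oxygen equivalent, so that ring C closure can give one product only, and removes the free hydroxyl that could add to the adjacent geranyl alkene or be O-acylated in the acidic acylation step.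

Step 10
Reactants: 18 methyl (S)-3-[3,4-dimethoxy-5-(triisopropylsilyloxy)phenyl]-3-[4-geranyl-3,5-bis(triisopropylsilyloxy)phenoxy]propanoate
Product: 20 (S)-3-[3,4-dimethoxy-5-(triisopropylsilyloxy)phenyl]-3-[4-geranyl-3,5-bis(triisopropylsilyloxy)phenoxy]propanoic acid, via trimethylstannyl ester 19 (not isolated)
Conditions: Me3SnOH (6 equiv), ClCH2CH2Cl, 70 °C; cold 0.5 M aq. HCl wash
Reagents that add atoms: trimethyltin hydroxide, C[Sn](C)(C)O
Why: Trimethyltin hydroxide cleaves methyl esters under nearly neutral conditions through the stannyl ester, which avoids the E1cB loss of the β-aryloxy group (and with it the stereocentre) that hydroxide could cause and leaves the aryl silyl ethers in place.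

Step 11
Reactants: 20 (S)-3-[3,4-dimethoxy-5-(triisopropylsilyloxy)phenyl]-3-[4-geranyl-3,5-bis(triisopropylsilyloxy)phenoxy]propanoic acid
Product: 22 (S)-2-[3,4-dimethoxy-5-(triisopropylsilyloxy)phenyl]-6-geranyl-5,7-bis(triisopropylsilyloxy)chroman-4-one, via mixed trifluoroacetic anhydride 21 (not isolated)
Conditions: (CF3CO)2O (1.5 equiv), CH2Cl2 (0.02 M), 0 °C; aq. NaHCO3
Reagents that add atoms: none
Why: Intramolecular Friedel–Crafts acylation through the mixed carboxylic–trifluoroacetic anhydride, in which the phloroglucinol-type ring A attacks through a six-membered transition state at either of the two equivalent carbons ortho to O1, faster than five-membered (indanone) closure onto ring B, while cold, dilute and short conditions protect the geranyl alkenes and the C2–O1 bond from the acid released.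

Step 12
Reactants: 22 (S)-2-[3,4-dimethoxy-5-(triisopropylsilyloxy)phenyl]-6-geranyl-5,7-bis(triisopropylsilyloxy)chroman-4-one
Product: 23 (2S)-6-geranyl-5,7-dihydroxy-2-(3-hydroxy-4,5-dimethoxyphenyl)chroman-4-one (target)
Conditions: Bu4NF (4 equiv), AcOH (4 equiv), THF, 0 °C → rt
Reagents that add atoms: none
Why: Fluoride cleaves the three aryl silyl ethers, and acetic acid buffering keeps the medium from becoming basic enough to open the 5-hydroxyflavanone to its chalcone, which would racemise C2; no acid touches the geranylresorcinol.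

**Compound list**

1 | methyl 3-hydroxy-4,5-dimethoxybenzoate | COC(=O)c1cc(O)c(OC)c(OC)c1 | starting material
2 | methyl 3,4-dimethoxy-5-(triisopropylsilyloxy)benzoate | COC(=O)c1cc(OC)c(OC)c(O[Si](C(C)C)(C(C)C)C(C)C)c1 | intermediate
3 | methyl 3-[3,4-dimethoxy-5-(triisopropylsilyloxy)phenyl]-3-oxopropanoate | COC(=O)CC(=O)c1cc(OC)c(OC)c(O[Si](C(C)C)(C(C)C)C(C)C)c1 | intermediate
4 | methyl (R)-3-hydroxy-3-[3,4-dimethoxy-5-(triisopropylsilyloxy)phenyl]propanoate | COc1cc([C@H](O)CC(=O)OC)cc(O[Si](C(C)C)(C(C)C)C(C)C)c1OC | intermediate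
5 | 3-ethoxycyclobut-2-en-1-one | CCOC1=CC(=O)C1 | starting material
6 | cyclobutane-1,3-dione | O=C1CC(=O)C1 | intermediate
7 | methyl (S)-3-[3,4-dimethoxy-5-(triisopropylsilyloxy)phenyl]-3-[(3-oxocyclobut-1-en-1-yl)oxy]propanoate | COc1cc([C@@H](OC2=CC(=O)C2)CC(=O)OC)cc(O[Si](C(C)C)(C(C)C)C(C)C)c1OC | intermediate
8 | geranyl bromide | BrC/C=C(\C)CCC=C(C)C | starting material
9 | (E)-5,9-dimethyldeca-4,8-dien-1-yne | C#CC/C=C(\C)CCC=C(C)C | intermediate
10 | lithium (E)-5,9-dimethyldeca-4,8-dien-1-yn-1-ide (not isolated) | [Li]C#CC/C=C(\C)CCC=C(C)C | intermediate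
11 | lithium (E)-5,9-dimethyldeca-4,8-dien-1-yn-1-olate (not isolated) | [Li]OC#CC/C=C(\C)CCC=C(C)C | intermediate
12 | (E)-5,9-dimethyl-1-(triisopropylsilyloxy)deca-4,8-dien-1-yne | CC(C)[Si](OC#CC/C=C(\C)CCC=C(C)C)(C(C)C)C(C)C | intermediate
13 | methyl (S)-3-[3,4-dimethoxy-5-(triisopropylsilyloxy)phenyl]-3-[(4-oxobuta-1,3-dien-2-yl)oxy]propanoate (vinylketene, not isolated) | COc1cc([C@@H](OC(=C)C=C=O)CC(=O)OC)cc(O[Si](C(C)C)(C(C)C)C(C)C)c1OC | intermediate
14 | methyl (3S)-3-[3,4-dimethoxy-5-(triisopropylsilyloxy)phenyl]-3-({1-[3-geranyl-4-oxo-2-(triisopropylsilyloxy)cyclobut-2-en-1-yl]vinyl}oxy)propanoate (4-vinylcyclobutenone, both epimers at the ring CH, not isolated) | COc1cc([C@@H](OC(=C)C2C(=O)C(C/C=C(\C)CCC=C(C)C)=C2O[Si](C(C)C)(C(C)C)C(C)C)CC(=O)OC)cc(O[Si](C(C)C)(C(C)C)C(C)C)c1OC | intermediate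
15 | methyl (S)-3-[3,4-dimethoxy-5-(triisopropylsilyloxy)phenyl]-3-{[5-geranyl-6-oxo-4-(triisopropylsilyloxy)hexa-1,3,5-trien-2-yl]oxy}propanoate (dienylketene, not isolated) | COc1cc([C@@H](OC(=C)C=C(O[Si](C(C)C)(C(C)C)C(C)C)C(C/C=C(\C)CCC=C(C)C)=C=O)CC(=O)OC)cc(O[Si](C(C)C)(C(C)C)C(C)C)c1OC | intermediate
16 | methyl (S)-3-[3,4-dimethoxy-5-(triisopropylsilyloxy)phenyl]-3-{[4-geranyl-5-oxo-3-(triisopropylsilyloxy)cyclohexa-1,3-dien-1-yl]oxy}propanoate (cyclohexadienone, not isolated) | COc1cc([C@@H](OC2=CC(O[Si](C(C)C)(C(C)C)C(C)C)=C(C/C=C(\C)CCC=C(C)C)C(=O)C2)CC(=O)OC)cc(O[Si](C(C)C)(C(C)C)C(C)C)c1OC | intermediate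
17 | methyl (S)-3-[3,4-dimethoxy-5-(triisopropylsilyloxy)phenyl]-3-[4-geranyl-3-hydroxy-5-(triisopropylsilyloxy)phenoxy]propanoate | COc1cc([C@@H](Oc2cc(O)c(C/C=C(\C)CCC=C(C)C)c(O[Si](C(C)C)(C(C)C)C(C)C)c2)CC(=O)OC)cc(O[Si](C(C)C)(C(C)C)C(C)C)c1OC | intermediate
18 | methyl (S)-3-[3,4-dimethoxy-5-(triisopropylsilyloxy)phenyl]-3-[4-geranyl-3,5-bis(triisopropylsilyloxy)phenoxy]propanoate | COc1cc([C@@H](Oc2cc(O[Si](C(C)C)(C(C)C)C(C)C)c(C/C=C(\C)CCC=C(C)C)c(O[Si](C(C)C)(C(C)C)C(C)C)c2)CC(=O)OC)cc(O[Si](C(C)C)(C(C)C)C(C)C)c1OC | intermediate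
19 | trimethylstannyl (S)-3-[3,4-dimethoxy-5-(triisopropylsilyloxy)phenyl]-3-[4-geranyl-3,5-bis(triisopropylsilyloxy)phenoxy]propanoate (not isolated) | COc1cc([C@@H](Oc2cc(O[Si](C(C)C)(C(C)C)C(C)C)c(C/C=C(\C)CCC=C(C)C)c(O[Si](C(C)C)(C(C)C)C(C)C)c2)CC(=O)O[Sn](C)(C)C)cc(O[Si](C(C)C)(C(C)C)C(C)C)c1OC | intermediate
20 | (S)-3-[3,4-dimethoxy-5-(triisopropylsilyloxy)phenyl]-3-[4-geranyl-3,5-bis(triisopropylsilyloxy)phenoxy]propanoic acid | COc1cc([C@@H](Oc2cc(O[Si](C(C)C)(C(C)C)C(C)C)c(C/C=C(\C)CCC=C(C)C)c(O[Si](C(C)C)(C(C)C)C(C)C)c2)CC(=O)O)cc(O[Si](C(C)C)(C(C)C)C(C)C)c1OC | intermediate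
21 | (S)-3-[3,4-dimethoxy-5-(triisopropylsilyloxy)phenyl]-3-[4-geranyl-3,5-bis(triisopropylsilyloxy)phenoxy]propanoic trifluoroacetic anhydride (not isolated) | COc1cc([C@@H](Oc2cc(O[Si](C(C)C)(C(C)C)C(C)C)c(C/C=C(\C)CCC=C(C)C)c(O[Si](C(C)C)(C(C)C)C(C)C)c2)CC(=O)OC(=O)C(F)(F)F)cc(O[Si](C(C)C)(C(C)C)C(C)C)c1OC | intermediate
22 | (S)-2-[3,4-dimethoxy-5-(triisopropylsilyloxy)phenyl]-6-geranyl-5,7-bis(triisopropylsilyloxy)chroman-4-one | COc1cc([C@@H]2CC(=O)c3c(cc(O[Si](C(C)C)(C(C)C)C(C)C)c(C/C=C(\C)CCC=C(C)C)c3O[Si](C(C)C)(C(C)C)C(C)C)O2)cc(O[Si](C(C)C)(C(C)C)C(C)C)c1OC | intermediate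
23 | (2S)-6-[(2E)-3,7-dimethylocta-2,6-dien-1-yl]-5,7-dihydroxy-2-(3-hydroxy-4,5-dimethoxyphenyl)chroman-4-one | COc1cc([C@@H]2CC(=O)c3c(cc(O)c(C/C=C(\C)CCC=C(C)C)c3O)O2)cc(O)c1OC | target

**Step count**

Total: 12 steps. Longest linear sequence: 9 steps (1, 2, 3, 5, 8, 9, 10, 11, 12); steps 4, 6 and 7 are side branches.

**Three steps most likely to fail**

1. Step 8 (benzannulation). The donor-stabilised cyclobutenone may open too slowly below the temperature at which the siloxyalkyne rearranges to a silylketene. The vinylketene may also be consumed by dimerisation or by acylating the product phenol before it meets the alkyne. Fallback, setting out from 4 and 8 and coming back at 18: ring A is taken from phloroglucinol and joined to the side chain by aryl ether formation. Phloroglucinol is C-alkylated with 8 (DBU, THF) to 2-geranylphloroglucinol F1. Exhaustive silylation (TIPSOTf, 2,6-lutidine) should give 2-geranyl-1,3,5-tris(triisopropylsilyloxy)benzene F2. One equivalent of Bu4NF at −78 °C should remove the least hindered silyl group, the one para to geranyl, to give 4-geranyl-3,5-bis(triisopropylsilyloxy)phenol F3. Mitsunobu etherification of F3 with the (R)-alcohol 4 (PPh3, DIAD, toluene) then inverts the carbinol carbon and should give 18.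

2. Step 11 (ring C closure). The trifluoroacetic acid released may start cationic cyclisation of the geranyl chain, ring A may be trifluoroacetylated, or the silyl ether flanking the reacting carbon may slow the closure. Fallback, setting out from 18 and coming back at 22: the acid-mediated acylation is replaced by a base-buffered amide activation (intramolecular Vilsmeier–Haack-type closure). Ester 18 is converted with Me2NH·HCl/AlMe3 into the N,N-dimethylamide F4. Tf2O with 2-chloropyridine in CH2Cl2 at −78 → 0 °C activates the amide, and ring A attacks to give the cyclic 4-(dimethyliminio)chroman triflate F5. Aqueous NaHCO3 hydrolysis of F5 should give ketone 22 without free strong acid.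

3. Step 5 (Mitsunobu etherification). The activated benzylic alcohol may undergo β-elimination to the cinnamate, the dione may be alkylated on carbon, or the dione may ring-open before it is alkylated. Fallback, setting out from 3 and 5 and coming back at 7: the ether is made by exchange with retention instead of displacement with inversion. Keto ester 3 is reduced with the enantiomeric catalyst RuCl[(S,S)-TsDPEN](p-cymene) in HCO2H/Et3N to the (S)-hydroxy ester F6. Acid-catalysed transetherification of 3-ethoxycyclobutenone 5 with F6 (pyridinium p-toluenesulfonate, toluene, 5 Å molecular sieves, ethanol removed under reduced pressure) should then give 7 with the C–O bond of the stereocentre untouched.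

**Further compounds**

F1 | step 8 | 2-geranylphloroglucinol, 2-[(2E)-3,7-dimethylocta-2,6-dien-1-yl]benzene-1,3,5-triol | Oc1cc(O)c(C/C=C(\C)CCC=C(C)C)c(O)c1
F2 | step 8 | 2-geranyl-1,3,5-tris(triisopropylsilyloxy)benzene | CC(C)[Si](Oc1cc(O[Si](C(C)C)(C(C)C)C(C)C)c(C/C=C(\C)CCC=C(C)C)c(O[Si](C(C)C)(C(C)C)C(C)C)c1)(C(C)C)C(C)C
F3 | step 8 | 4-geranyl-3,5-bis(triisopropylsilyloxy)phenol | Oc1cc(O[Si](C(C)C)(C(C)C)C(C)C)c(C/C=C(\C)CCC=C(C)C)c(O[Si](C(C)C)(C(C)C)C(C)C)c1
F4 | step 11 | (S)-3-[3,4-dimethoxy-5-(triisopropylsilyloxy)phenyl]-3-[4-geranyl-3,5-bis(triisopropylsilyloxy)phenoxy]-N,N-dimethylpropanamide | COc1cc([C@@H](Oc2cc(O[Si](C(C)C)(C(C)C)C(C)C)c(C/C=C(\C)CCC=C(C)C)c(O[Si](C(C)C)(C(C)C)C(C)C)c2)CC(=O)N(C)C)cc(O[Si](C(C)C)(C(C)C)C(C)C)c1OC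
F5 | step 11 | (S)-N-{2-[3,4-dimethoxy-5-(triisopropylsilyloxy)phenyl]-6-geranyl-5,7-bis(triisopropylsilyloxy)chroman-4-ylidene}-N-methylmethanaminium triflate | COc1cc([C@@H]2CC(=[N+](C)C)c3c(cc(O[Si](C(C)C)(C(C)C)C(C)C)c(C/C=C(\C)CCC=C(C)C)c3O[Si](C(C)C)(C(C)C)C(C)C)O2)cc(O[Si](C(C)C)(C(C)C)C(C)C)c1OC.[O-]S(=O)(=O)C(F)(F)F
F6 | step 5 | methyl (S)-3-hydroxy-3-[3,4-dimethoxy-5-(triisopropylsilyloxy)phenyl]propanoate | COc1cc([C@@H](O)CC(=O)OC)cc(O[Si](C(C)C)(C(C)C)C(C)C)c1OC
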